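Everything rests on cutting ring C, the terminal 5-alkylresorcinol, into a four-carbon and a two-carbon piece. Ring C carries only O at C3 and C5 and the side-chain CH2 at C1, while C2, C4 and C6 are CH. This 1,3,5 pattern is what a 3-alkylcyclobutenone and an O-silylated ethynol deliver. The fully assembled tetraester, with rings A and B as benzyl ethers and a cyclobut-2-enone at the chain end, is heated with (triisopropylsilyloxy)acetylene. One neutral, purely thermal operation forms two C–C bonds and the aromatic ring without touching the four stereocentres or the β-acyloxy esters. Desilylation and hydrogenolysis finish the synthesis.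

Key step: step 17

Assumption: chloroacetaldehyde is used as the anhydrous monomer, obtained by extracting the commercial aqueous solution into CH2Cl2 and drying it (not counted as a step). All other starting materials are taken as catalogue compounds, and all four carbinol centres of the target are (R).

Step 1
Reactants: 1 orsellinic acid (2,4-dihydroxy-6-methylbenzoic acid)
Product: 2 benzyl 2,4-bis(benzyloxy)-6-methylbenzoate
Conditions: BnBr (3.5 equiv), K2CO3 (4 equiv), DMF, rt → 60 °C
Reagents that add atoms: benzyl bromide BrCc1ccccc1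
Why: Williamson-type O-alkylation, in which carbonate deprotonates the acid and both phenols and each oxygen is benzylated by SN2, so the decarboxylation-prone acid is capped first and the chelated ortho phenol follows on warming.

Step 2
Reactants: 2 benzyl 2,4-bis(benzyloxy)-6-methylbenzoate
Product: 3 2,4-bis(benzyloxy)-6-methylbenzoic acid
Conditions: KOH (10 equiv), MeOH/1,4-dioxane/H2O, reflux; then 1 M HCl
Reagents that add atoms: potassium hydroxide [K+].[OH-]
Why: Saponification by acyl–oxygen cleavage of the hindered benzyl ester needs forcing hydroxide, which is harmless here because aryl benzyl ethers resist base and no stereocentre or labile ester is present yet.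

Step 3
Reactants: 3 2,4-bis(benzyloxy)-6-methylbenzoic acid; 4 tert-butyl (R)-3-hydroxybutanoate
Product: 6 tert-butyl (R)-3-[2,4-bis(benzyloxy)-6-methylbenzoyloxy]butanoate, via 2,4-bis(benzyloxy)-6-methylbenzoyl chloride 5 (not isolated)
Conditions: Me2C=C(Cl)NMe2 (1.2 equiv), CH2Cl2, 0 °C → rt; then 4 (1.5 equiv), Et3N (2 equiv), DMAP (0.5 equiv), 0 °C → rt
Reagents that add atoms: none
Why: Acid chloride esterification with DMAP catalysis, in which the neutral chloroenamine makes the doubly ortho-substituted aroyl chloride without HCl and the acylpyridinium ion acylates the secondary OH with retention, since the C–O bond of the stereocentre is not touched.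

Step 4
Reactants: 6 tert-butyl (R)-3-[2,4-bis(benzyloxy)-6-methylbenzoyloxy]butanoate
Product: 7 (R)-3-[2,4-bis(benzyloxy)-6-methylbenzoyloxy]butanoic acid
Conditions: TFA/CH2Cl2 (1:4), 0 °C → rt
Reagents that add atoms: none
Why: Acidolysis of the tert-butyl ester (alkyl–oxygen cleavage with loss of isobutene) frees the acid without any base, so E1cB loss of the β-aroyloxy group cannot start, and aryl benzyl ethers survive short contact with dilute TFA.

Step 5
Reactants: 8 1,3-bis(benzyloxy)-5-bromobenzene; 9 (R)-propylene oxide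
Product: 11 (R)-1-[3,5-bis(benzyloxy)phenyl]propan-2-ol, via 3,5-bis(benzyloxy)phenylmagnesium bromide 10 (not isolated)
Conditions: Mg, THF, reflux; then CuI (10 mol %), 9 (1.3 equiv), −30 → 0 °C; aq. NH4Cl
Reagents that add atoms: none
Why: Copper-catalysed epoxide opening by an aryl Grignard reagent, in which SN2 attack at the unsubstituted CH2 leaves the C–O bond of the stereocentre intact, so the (R)-epoxide gives the (R)-alcohol.

Step 6
Reactants: 7 (R)-3-[2,4-bis(benzyloxy)-6-methylbenzoyloxy]butanoic acid; 11 (R)-1-[3,5-bis(benzyloxy)phenyl]propan-2-ol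
Product: 12 (R)-1-[3,5-bis(benzyloxy)phenyl]propan-2-yl (R)-3-[2,4-bis(benzyloxy)-6-methylbenzoyloxy]butanoate
Conditions: EDC·HCl (1.3 equiv), DMAP (0.1 equiv), CH2Cl2, 0 °C → rt
Reagents that add atoms: none
Why: Steglich-type carbodiimide esterification of an unhindered aliphatic acid with a secondary alcohol, which retains both stereocentres, while the low temperature and the small DMAP charge keep elimination of the activated β-acyloxy acid in check.

Step 7
Reactants: 12 (R)-1-[3,5-bis(benzyloxy)phenyl]propan-2-yl (R)-3-[2,4-bis(benzyloxy)-6-methylbenzoyloxy]butanoate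
Product: 14 (R)-1-[3,5-bis(benzyloxy)-2-formylphenyl]propan-2-yl (R)-3-[2,4-bis(benzyloxy)-6-methylbenzoyloxy]butanoate, via ring B aryl-CH=NMe2 iminium chloride 13 (not isolated)
Conditions: POCl3 (2 equiv), DMF, 0 °C → rt; then aq. NaOAc, rt
Reagents that add atoms: N,N-dimethylformamide CN(C)C=O; water O
Why: Vilsmeier–Haack formylation, for which only ring B (two ether donors, no acyl group) is nucleophilic enough, with attack at C2 next to the side chain (para to one OBn, ortho to the other) as is usual for orcinol-type diethers, while ring A is deactivated by its ester.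

Step 8
Reactants: 14 (R)-1-[3,5-bis(benzyloxy)-2-formylphenyl]propan-2-yl (R)-3-[2,4-bis(benzyloxy)-6-methylbenzoyloxy]butanoate
Product: 15 2,4-bis(benzyloxy)-6-[(R)-2-{(R)-3-[2,4-bis(benzyloxy)-6-methylbenzoyloxy]butanoyloxy}propyl]benzoic acid
Conditions: NaClO2, NaH2PO4, 2-methyl-2-butene (excess), t-BuOH/THF/H2O, 0 °C → rt
Reagents that add atoms: sodium chlorite [Na+].[O-]Cl=O
Why: Pinnick oxidation turns the aldehyde into the acid in a weakly acidic buffer that leaves the β-acyloxy ester alone, and the alkene scavenges HOCl before it can chlorinate the electron-rich rings.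

Step 9
Reactants: 15 2,4-bis(benzyloxy)-6-[(R)-2-{(R)-3-[2,4-bis(benzyloxy)-6-methylbenzoyloxy]butanoyloxy}propyl]benzoic acid; 4 tert-butyl (R)-3-hydroxybutanoate
Product: 17 tert-butyl (R)-3-(aroyloxy)butanoate whose aroyl group is the acyl residue of 15 (all-R triester), via acid chloride of 15 16 (not isolated)
Conditions: Me2C=C(Cl)NMe2 (1.3 equiv), CH2Cl2, 0 °C → rt; then 4 (3 equiv), Et3N (2 equiv), DMAP (0.5 equiv), 0 °C → rt
Reagents that add atoms: none
Why: The same neutral acid chloride esterification with DMAP catalysis as in step 3, now driven by an excess of the cheap alcohol 4, with retention at all stereocentres because only the acyl carbon reacts.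

Step 10
Reactants: 17 all-R tert-butyl triester
Product: 18 (R)-3-(aroyloxy)butanoic acid whose aroyl group is the acyl residue of 15 (all-R chain acid)
Conditions: TFA/CH2Cl2 (1:4), 0 °C → rt
Reagents that add atoms: none
Why: Acidolysis of the tert-butyl ester as in step 4, selective because the three other esters are aryl or secondary alkyl esters that do not ionise under these conditions.

Step 11
Reactants: 9 (R)-propylene oxide
Product: 19 (R)-pent-4-yn-2-ol
Conditions: LiC≡CH·H2NCH2CH2NH2 (1.2 equiv), DMSO, 0 °C → rt; H2O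
Reagents that add atoms: lithium acetylide–ethylenediamine complex [Li]C#C.NCCN
Why: SN2 opening of the epoxide by acetylide at the terminal carbon, which leaves the stereocentre untouched and so gives the (R)-alcohol.

Step 12
Reactants: 18 all-R chain acid; 19 (R)-pent-4-yn-2-ol
Product: 20 (R)-pent-4-yn-2-yl ester of 18 (all-R tetraester with terminal alkyne)
Conditions: 19 (1.5 equiv), EDC·HCl (1.3 equiv), DMAP (0.1 equiv), CH2Cl2, 0 °C → rt
Reagents that add atoms: none
Why: Steglich-type esterification of the unhindered aliphatic acid terminus with a small secondary alcohol used in excess, with retention at every stereocentre and no effect on the alkyne.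

Step 13
Reactants: 20 all-R tetraester alkyne; 21 trichloroacetyl chloride
Product: 22 (R)-1-(4,4-dichloro-3-oxocyclobut-1-en-1-yl)propan-2-yl ester of 18
Conditions: 21 (4 equiv, slow addition), Zn–Cu couple (8 equiv), Et2O/DME (3:1), rt → 35 °C
Reagents that add atoms: none
Why: [2+2] cycloaddition of dichloroketene, released from 21 by zinc, to the terminal alkyne as the only ketenophile in 20, with the ketene carbonyl carbon bonding to the terminal CH and CCl2 to the substituted carbon so that the chain sits at C3, while DME ties up ZnCl2.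

Step 14
Reactants: 22 chain 4,4-dichlorocyclobutenone
Product: 23 (R)-1-(3-oxocyclobut-1-en-1-yl)propan-2-yl ester of 18 (chain cyclobutenone with rings A and B benzylated)
Conditions: Zn dust (5 equiv), AcOH (5 equiv), TMEDA (5 equiv), EtOH/THF, 0 °C → rt
Reagents that add atoms: none
Why: Reductive dechlorination of the α,α-dichloroketone by zinc through zinc enolates protonated by AcOH, the standard follow-up to dichloroketene adducts, in a TMEDA/AcOH buffer mild enough for the esters, the benzyl ethers and the homoallylic acyloxy group.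

Step 15
Reactants: 24 chloroacetaldehyde
Product: 25 (Z)-(2-chloroethenyloxy)triisopropylsilane
Conditions: TIPSOTf (1.05 equiv), Et3N (1.3 equiv), CH2Cl2, 0 °C
Reagents that add atoms: triisopropylsilyl triflate CC(C)[Si](OS(=O)(=O)C(F)(F)F)(C(C)C)C(C)C
Why: Soft enolisation and O-silylation (silyl enol ether formation) of the acidified α-chloro aldehyde, which should favour the Z enol ether, and any E isomer leads to the same alkyne in the next step.

Step 16
Reactants: 25 (Z)-(2-chloroethenyloxy)triisopropylsilane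
Product: 27 (triisopropylsilyloxy)acetylene, via lithium (triisopropylsilyloxy)acetylide 26 (not isolated)
Conditions: LiN(iPr)2 (2.2 equiv), THF, −78 °C; then H2O
Reagents that add atoms: none
Why: Dehydrohalogenation of a 2-halovinyl ether by a lithium amide (anti E2 of HCl from the Z isomer), the classical entry to oxygenated acetylenes, which keeps the preformed O–Si bond and so avoids the C- versus O-silylation problem of an ynolate.

Step 17
Reactants: 23 chain cyclobutenone; 27 (triisopropylsilyloxy)acetylene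
Product: 32 tetra-O-benzylhansforester A with ring C as 3-hydroxy-5-(triisopropylsilyloxy)phenyl, via vinylketene 28 (not isolated), via 4-vinylcyclobutenone 29 (not isolated), via dienylketene 30 (not isolated), via cyclohexa-2,4-dienone 31 (not isolated)
Conditions: 27 (3 equiv), toluene (0.2 M), argon, 80 °C then 110 °C, sealed tube
Reagents that add atoms: none
Why: This is the Danheiser benzannulation, known for 3-alkylcyclobutenones and trialkylsilyloxyalkynes: near 80 °C the ring of 23 opens by four-electron electrocyclic cleavage of its C1–C4 bond to vinylketene 28, and the nucleophilic CH carbon of 27 attacks the ketene carbonyl carbon (old C1) while the O-bearing alkyne carbon bonds to the ketene α-carbon (old C2), a [2+2] cycloaddition that gives 29. On further heating 29 opens (four electrons, old C1–C2 bond) to dienylketene 30. Ring C then closes by six-electron electrocyclisation between old C1 and old C4 to dienone 31, which tautomerises to phenol 32, so that old C3 becomes C1 of ring C (side chain), old C1 becomes C3 (OH) and the O-bearing alkyne carbon becomes C5 (OTIPS). No stereocentre appears in 32 (the one in 29 is transient) and the four carbinol centres take no part. The selectivity needed is regiochemical and is secured by the polarisation of the ynol ether, which allows only the 1,3,5 pattern. Chemoselectivity is secured by the substrate design, since 23 has no free OH or NH to trap a ketene and the excess of 27 should intercept 28 before the phenol of 32 can be acylated.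

Step 18
Reactants: 32 ring C mono-TIPS ether
Product: 33 tetra-O-benzylhansforester A (rings A and B benzylated and ring C a free resorcinol)
Conditions: Bu4NF/AcOH (1:1, 1.5 equiv), THF, 0 °C
Reagents that add atoms: none
Why: Fluoride-induced cleavage of the aryl silyl ether, fast because phenoxide is a good leaving group from silicon, with AcOH buffering fluoride and phenoxide so that the β-acyloxy esters see no base.

Step 19
Reactants: 33 tetra-O-benzylhansforester A
Product: 34 hansforester A
Conditions: H2 (1 atm), 10% Pd/C, EtOAc/EtOH, rt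
Reagents that add atoms: none
Why: Catalytic hydrogenolysis removes the four aryl benzyl ethers under neutral conditions, and the ester C–O bonds are homobenzylic rather than benzylic, so they and the four stereocentres stay intact.

Compound list
1 | orsellinic acid | Cc1cc(O)cc(O)c1C(=O)O | starting material
2 | benzyl 2,4-bis(benzyloxy)-6-methylbenzoate | Cc1cc(OCc2ccccc2)cc(OCc2ccccc2)c1C(=O)OCc1ccccc1 | intermediate
3 | 2,4-bis(benzyloxy)-6-methylbenzoic acid | Cc1cc(OCc2ccccc2)cc(OCc2ccccc2)c1C(=O)O | intermediate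
4 | tert-butyl (R)-3-hydroxybutanoate | C[C@@H](O)CC(=O)OC(C)(C)C | starting material
5 | 2,4-bis(benzyloxy)-6-methylbenzoyl chloride | Cc1cc(OCc2ccccc2)cc(OCc2ccccc2)c1C(=O)Cl | intermediate
6 | tert-butyl (R)-3-[2,4-bis(benzyloxy)-6-methylbenzoyloxy]butanoate | Cc1cc(OCc2ccccc2)cc(OCc2ccccc2)c1C(=O)O[C@H](C)CC(=O)OC(C)(C)C | intermediate
7 | (R)-3-[2,4-bis(benzyloxy)-6-methylbenzoyloxy]butanoic acid | Cc1cc(OCc2ccccc2)cc(OCc2ccccc2)c1C(=O)O[C@H](C)CC(=O)O | intermediate
8 | 1,3-bis(benzyloxy)-5-bromobenzene | Brc1cc(OCc2ccccc2)cc(OCc2ccccc2)c1 | starting material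
9 | (R)-propylene oxide | C[C@@H]1CO1 | starting material
10 | 3,5-bis(benzyloxy)phenylmagnesium bromide | Br[Mg]c1cc(OCc2ccccc2)cc(OCc2ccccc2)c1 | intermediate
11 | (R)-1-[3,5-bis(benzyloxy)phenyl]propan-2-ol | C[C@@H](O)Cc1cc(OCc2ccccc2)cc(OCc2ccccc2)c1 | intermediate
12 | (R)-1-[3,5-bis(benzyloxy)phenyl]propan-2-yl (R)-3-[2,4-bis(benzyloxy)-6-methylbenzoyloxy]butanoate | Cc1cc(OCc2ccccc2)cc(OCc2ccccc2)c1C(=O)O[C@H](C)CC(=O)O[C@H](C)Cc1cc(OCc2ccccc2)cc(OCc2ccccc2)c1 | intermediate
13 | ring B C2 dimethyliminium chloride of 12 | Cc1cc(OCc2ccccc2)cc(OCc2ccccc2)c1C(=O)O[C@H](C)CC(=O)O[C@H](C)Cc1cc(OCc2ccccc2)cc(OCc2ccccc2)c1C=[N+](C)C.[Cl-] | intermediate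
14 | (R)-1-[3,5-bis(benzyloxy)-2-formylphenyl]propan-2-yl (R)-3-[2,4-bis(benzyloxy)-6-methylbenzoyloxy]butanoate | Cc1cc(OCc2ccccc2)cc(OCc2ccccc2)c1C(=O)O[C@H](C)CC(=O)O[C@H](C)Cc1cc(OCc2ccccc2)cc(OCc2ccccc2)c1C=O | intermediate
15 | 2,4-bis(benzyloxy)-6-[(R)-2-{(R)-3-[2,4-bis(benzyloxy)-6-methylbenzoyloxy]butanoyloxy}propyl]benzoic acid | Cc1cc(OCc2ccccc2)cc(OCc2ccccc2)c1C(=O)O[C@H](C)CC(=O)O[C@H](C)Cc1cc(OCc2ccccc2)cc(OCc2ccccc2)c1C(=O)O | intermediate
16 | acid chloride of 15 | Cc1cc(OCc2ccccc2)cc(OCc2ccccc2)c1C(=O)O[C@H](C)CC(=O)O[C@H](C)Cc1cc(OCc2ccccc2)cc(OCc2ccccc2)c1C(=O)Cl | intermediate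
17 | tert-butyl (R)-3-(aroyloxy)butanoate, aroyl = acyl residue of 15 | Cc1cc(OCc2ccccc2)cc(OCc2ccccc2)c1C(=O)O[C@H](C)CC(=O)O[C@H](C)Cc1cc(OCc2ccccc2)cc(OCc2ccccc2)c1C(=O)O[C@H](C)CC(=O)OC(C)(C)C | intermediate
18 | (R)-3-(aroyloxy)butanoic acid, aroyl = acyl residue of 15 (chain acid) | Cc1cc(OCc2ccccc2)cc(OCc2ccccc2)c1C(=O)O[C@H](C)CC(=O)O[C@H](C)Cc1cc(OCc2ccccc2)cc(OCc2ccccc2)c1C(=O)O[C@H](C)CC(=O)O | intermediate
19 | (R)-pent-4-yn-2-ol | C[C@@H](O)CC#C | intermediate
20 | (R)-pent-4-yn-2-yl ester of 18 | Cc1cc(OCc2ccccc2)cc(OCc2ccccc2)c1C(=O)O[C@H](C)CC(=O)O[C@H](C)Cc1cc(OCc2ccccc2)cc(OCc2ccccc2)c1C(=O)O[C@H](C)CC(=O)O[C@H](C)CC#C | intermediate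
21 | trichloroacetyl chloride | ClC(=O)C(Cl)(Cl)Cl | starting material
22 | (R)-1-(4,4-dichloro-3-oxocyclobut-1-en-1-yl)propan-2-yl ester of 18 | Cc1cc(OCc2ccccc2)cc(OCc2ccccc2)c1C(=O)O[C@H](C)CC(=O)O[C@H](C)Cc1cc(OCc2ccccc2)cc(OCc2ccccc2)c1C(=O)O[C@H](C)CC(=O)O[C@H](C)CC1=CC(=O)C1(Cl)Cl | intermediate
23 | (R)-1-(3-oxocyclobut-1-en-1-yl)propan-2-yl ester of 18 (chain cyclobutenone) | Cc1cc(OCc2ccccc2)cc(OCc2ccccc2)c1C(=O)O[C@H](C)CC(=O)O[C@H](C)Cc1cc(OCc2ccccc2)cc(OCc2ccccc2)c1C(=O)O[C@H](C)CC(=O)O[C@H](C)CC1=CC(=O)C1 | intermediate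
24 | chloroacetaldehyde | ClCC=O | starting material
25 | (Z)-(2-chloroethenyloxy)triisopropylsilane | Cl/C=C\O[Si](C(C)C)(C(C)C)C(C)C | intermediate
26 | lithium (triisopropylsilyloxy)acetylide | [Li]C#CO[Si](C(C)C)(C(C)C)C(C)C | intermediate
27 | (triisopropylsilyloxy)acetylene | C#CO[Si](C(C)C)(C(C)C)C(C)C | intermediate
28 | chain vinylketene | Cc1cc(OCc2ccccc2)cc(OCc2ccccc2)c1C(=O)O[C@H](C)CC(=O)O[C@H](C)Cc1cc(OCc2ccccc2)cc(OCc2ccccc2)c1C(=O)O[C@H](C)CC(=O)O[C@H](C)CC(=C)C=C=O | intermediate
29 | chain 3-silyloxy-4-vinylcyclobut-2-enone (ring sp3 centre undefined) | Cc1cc(OCc2ccccc2)cc(OCc2ccccc2)c1C(=O)O[C@H](C)CC(=O)O[C@H](C)Cc1cc(OCc2ccccc2)cc(OCc2ccccc2)c1C(=O)O[C@H](C)CC(=O)O[C@H](C)CC(=C)C1C(=O)C=C1O[Si](C(C)C)(C(C)C)C(C)C | intermediate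
30 | chain dienylketene (ketenyl and vinyl groups cis) | Cc1cc(OCc2ccccc2)cc(OCc2ccccc2)c1C(=O)O[C@H](C)CC(=O)O[C@H](C)Cc1cc(OCc2ccccc2)cc(OCc2ccccc2)c1C(=O)O[C@H](C)CC(=O)O[C@H](C)CC(=C)/C=C(/O[Si](C(C)C)(C(C)C)C(C)C)C=C=O | intermediate
31 | chain 3-silyloxy-5-alkylcyclohexa-2,4-dienone | Cc1cc(OCc2ccccc2)cc(OCc2ccccc2)c1C(=O)O[C@H](C)CC(=O)O[C@H](C)Cc1cc(OCc2ccccc2)cc(OCc2ccccc2)c1C(=O)O[C@H](C)CC(=O)O[C@H](C)CC1=CC(O[Si](C(C)C)(C(C)C)C(C)C)=CC(=O)C1 | intermediate
32 | tetra-O-benzylhansforester A, ring C mono-TIPS ether | Cc1cc(OCc2ccccc2)cc(OCc2ccccc2)c1C(=O)O[C@H](C)CC(=O)O[C@H](C)Cc1cc(OCc2ccccc2)cc(OCc2ccccc2)c1C(=O)O[C@H](C)CC(=O)O[C@H](C)Cc1cc(O)cc(O[Si](C(C)C)(C(C)C)C(C)C)c1 | intermediate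
33 | tetra-O-benzylhansforester A | Cc1cc(OCc2ccccc2)cc(OCc2ccccc2)c1C(=O)O[C@H](C)CC(=O)O[C@H](C)Cc1cc(OCc2ccccc2)cc(OCc2ccccc2)c1C(=O)O[C@H](C)CC(=O)O[C@H](C)Cc1cc(O)cc(O)c1 | intermediate
34 | hansforester A | Cc1cc(O)cc(O)c1C(=O)O[C@H](C)CC(=O)O[C@H](C)Cc1cc(O)cc(O)c1C(=O)O[C@H](C)CC(=O)O[C@H](C)Cc1cc(O)cc(O)c1 | target

Total step count: 19
Longest linear sequence: 15 steps (1, 2, 3, 4, 6, 7, 8, 9, 10, 12, 13, 14, 17, 18, 19)

Three steps most likely to fail

Step 17 (benzannulation). The vinylketene may be consumed by self-condensation or by O-acylation of the phenol that the reaction itself produces. Long heating may also cause loss of the carboxylic acid from the homoallylic ester position before the cycloaddition occurs. The fallback brings ring C in ready-made instead of building it. It sets out from acid 18 and alcohol 11, both already in the route. Carbodiimide esterification (EDC·HCl, DMAP, CH2Cl2, 0 °C) should give hexa-O-benzylhansforester A F1. Hydrogenolysis of all six benzyl ethers (H2, 10% Pd/C, EtOAc/EtOH) comes back to the route at target 34.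

Step 13 (dichloroketene cycloaddition on the full chain). The cycloaddition may be sluggish on a large, dilute substrate while the ketene is lost to self-condensation. ZnCl2 may also promote ether cleavage or chloride migration. The fallback builds the four-membered ring on the small alkyne and attaches it last. It sets out from 19.
- Silylation (TBSCl, imidazole, DMF) should give (R)-tert-butyldimethyl(pent-4-yn-2-yloxy)silane F2.
- Dichloroketene addition (21, Zn–Cu couple, Et2O/DME) should give (R)-3-[2-(tert-butyldimethylsilyloxy)propyl]-4,4-dichlorocyclobut-2-en-1-one F3.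
- Zn/AcOH/TMEDA should give (R)-3-[2-(tert-butyldimethylsilyloxy)propyl]cyclobut-2-en-1-one F4.
- Aqueous HF in MeCN at 0 °C should give (R)-3-(2-hydroxypropyl)cyclobut-2-en-1-one F5.
- Esterification of F5 with acid 18 (EDC·HCl, DMAP 0.05 equiv, CH2Cl2, −10 °C) comes back to the route at 23.

Step 9 (acylation by the doubly ortho-substituted ring B acid chloride). Acyl transfer to the secondary alcohol may be so slow that loss of an ortho benzyl group from the acid chloride, or elimination to a crotonate, takes over. The fallback inverts the roles of the partners in a Mitsunobu reaction, in which the hindered carboxylate is the nucleophile and the carbinol carbon the electrophile. It sets out from acid 15 and purchased tert-butyl (S)-3-hydroxybutanoate F6. PPh3 and DIAD in toluene at 0 °C should give, by SN2 inversion, the (R)-configured ester, and the fallback comes back to the route at 17.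

Further compounds
F1 | step 17 | hexa-O-benzylhansforester A | Cc1cc(OCc2ccccc2)cc(OCc2ccccc2)c1C(=O)O[C@H](C)CC(=O)O[C@H](C)Cc1cc(OCc2ccccc2)cc(OCc2ccccc2)c1C(=O)O[C@H](C)CC(=O)O[C@H](C)Cc1cc(OCc2ccccc2)cc(OCc2ccccc2)c1
F2 | step 13 | (R)-tert-butyldimethyl(pent-4-yn-2-yloxy)silane | C[C@@H](O[Si](C)(C)C(C)(C)C)CC#C
F3 | step 13 | (R)-3-[2-(tert-butyldimethylsilyloxy)propyl]-4,4-dichlorocyclobut-2-en-1-one | C[C@@H](O[Si](C)(C)C(C)(C)C)CC1=CC(=O)C1(Cl)Cl
F4 | step 13 | (R)-3-[2-(tert-butyldimethylsilyloxy)propyl]cyclobut-2-en-1-one | C[C@@H](O[Si](C)(C)C(C)(C)C)CC1=CC(=O)C1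
F5 | step 13 | (R)-3-(2-hydroxypropyl)cyclobut-2-en-1-one | C[C@@H](O)CC1=CC(=O)C1
F6 | step 9 | tert-butyl (S)-3-hydroxybutanoate | C[C@H](O)CC(=O)OC(C)(C)C
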